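**Assumption and notation (one line):** both enantiomers of t-Bu-box (2,2'-(propane-2,2-diyl)bis(4-tert-butyl-4,5-dihydrooxazole)), a commercial ketoreductase screening panel and the named reagents count as commercially available; C-numbers are gibberellane numbers of the target; PMB = 4-methoxybenzyl, TMSE = 2-(trimethylsilyl)ethyl, TES = triethylsilyl.

## Retrosynthetic overview

1. GA55 ⇐ ketoreductase reduction of the 3-ketone ⇐ 1β-hydroxy-3-ketone ⇐ 1β,2β-epoxy-3-ketone ⇐ Δ1-3-ketone.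
2. Ring A ⇐ ring-closing metathesis of a C10 vinyl group with the acrolein aldol adduct at C4 of the 19,10-lactone.
3. Lactone ⇐ intramolecular Michael addition of a C10 propanoate onto the Δ5-7-ester; C10 carbinol ⇐ vinyl addition to the ring B ketone; ring B ⇐ ring-closing metathesis of an acrylate with a C10 vinyl carbinol.
4. Ring D ⇐ SmI2 ketyl–alkyne cyclisation; quaternary C8 ⇐ Sakurai allylation trans to the C9 substituent of a cyclohexenone.
5. Ring C ⇐ [Cu((R,R)-t-Bu-box)](SbF6)2-catalysed Diels–Alder reaction (sets C9); ring order C → D → B → lactone → A.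

## Route

**Step 1**
Reactants: 1 3-acryloyl-1,3-oxazolidin-2-one; 2 (E)-buta-1,3-dien-1-yl acetate
Product: 3 3-{[(1R,2S)-2-acetoxycyclohex-3-en-1-yl]carbonyl}-1,3-oxazolidin-2-one
Conditions: [Cu((R,R)-t-Bu-box)](SbF6)2 (5 mol %), CH2Cl2, −20 °C
Reagents that add atoms: none
Why: Enantioselective Diels–Alder reaction in which the imide chelates the square-planar divalent copper centre of [Cu((R,R)-t-Bu-box)](SbF6)2 and one face of the dienophile is shielded, so the endo "ortho" adduct forms with C9 set by the catalyst and the acetoxy group cis to it.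

**Step 2**
Reactants: 3 Diels–Alder adduct
Product: 4 (1S,6S)-6-(hydroxymethyl)cyclohex-2-en-1-ol
Conditions: LiBH4, MeOH (2 equiv), THF, 0 °C to rt
Reagents that add atoms: none
Why: Hydride reduction cleaves the imide to the primary alcohol and removes the acetate without touching either stereocentre.

**Step 3**
Reactants: 4 diol
Product: 6 (1S,6S)-6-[(4-methoxybenzyloxy)methyl]cyclohex-2-en-1-ol, via dibutylstannylene acetal 5 (not isolated)
Conditions: Bu2SnO, toluene, reflux (−H2O); then 4-MeOC6H4CH2Cl, Bu4NI (cat.), 80 °C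
Reagents that add atoms: 4-methoxybenzyl chloride, COc1ccc(CCl)cc1
Why: Stannylene-acetal-mediated O-alkylation occurs selectively at the primary oxygen.

**Step 4**
Reactants: 6 allylic alcohol
Product: 7 (6S)-6-[(4-methoxybenzyloxy)methyl]cyclohex-2-en-1-one
Conditions: Dess–Martin periodinane, CH2Cl2, 0 °C; used directly
Reagents that add atoms: none
Why: Dess–Martin oxidation under non-basic conditions gives the enone without epimerising the α-stereocentre C9.

**Step 5**
Reactants: 7 enone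
Product: 8 TMSE 2-[(6S)-1-hydroxy-6-(PMB-oxymethyl)cyclohex-2-en-1-yl]acetate (both C1 epimers)
Conditions: LiN(iPr)2, CH3CO2CH2CH2SiMe3, THF, −78 °C; then 7; AcOH, −78 °C
Reagents that add atoms: 2-(trimethylsilyl)ethyl acetate, CC(=O)OCC[Si](C)(C)C
Why: Kinetic 1,2-addition (aldol addition) of the lithium ester enolate to the enone carbonyl installs C6–C7; the new carbinol centre is destroyed in the next step.

**Step 6**
Reactants: 8 tertiary allylic alcohol
Product: 9 TMSE 2-[(6R)-6-(PMB-oxymethyl)-3-oxocyclohex-1-en-1-yl]acetate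
Conditions: [C5H5NH][CrO3Cl], 4 Å sieves, CH2Cl2, rt
Reagents that add atoms: pyridinium chlorochromate, [O-][Cr](=O)(=O)Cl.c1cc[nH+]cc1
Why: Babler–Dauben oxidative transposition ([3,3] shift of the chromate ester, then oxidation) moves the oxygen to C13 and gives the β-substituted enone.

**Step 7**
Reactants: 9 enone
Product: 10 TMSE 2-[(1R,2R)-1-allyl-2-(PMB-oxymethyl)-5-oxocyclohexyl]acetate
Conditions: CH2=CHCH2SiMe3, TiCl4, CH2Cl2, −78 °C
Reagents that add atoms: allyltrimethylsilane, C=CC[Si](C)(C)C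
Why: Hosomi–Sakurai conjugate allylation attacks axially, anti to the pseudoaxial CH2OPMB group at C9, and so creates quaternary C8 with the allyl group trans and the acetate arm cis to C10.

**Step 8**
Reactants: 10 allyl ketone
Product: 11 TMSE 2-[(1R,2R)-2-(PMB-oxymethyl)-5-oxo-1-(2-oxoethyl)cyclohexyl]acetate
Conditions: OsO4 (2 mol %), NaIO4, 2,6-lutidine, dioxane/H2O, rt
Reagents that add atoms: sodium periodate, [Na+].[O-]I(=O)(=O)=O
Why: Lemieux–Johnson cleavage of the only alkene gives the aldehyde and avoids ozone, which would attack the PMB ether.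

**Step 9**
Reactants: 11 keto aldehyde
Product: 12 TMSE 2-[(1R,2R)-2-(PMB-oxymethyl)-5-oxo-1-(prop-2-ynyl)cyclohexyl]acetate
Conditions: dimethyl (1-diazo-2-oxopropyl)phosphonate, K2CO3, MeOH, 0 °C to rt
Reagents that add atoms: dimethyl (1-diazo-2-oxopropyl)phosphonate, CC(=O)C(=[N+]=[N-])P(=O)(OC)OC
Why: Ohira–Bestmann (Seyferth–Gilbert) homologation converts the aldehyde, far faster than the ketone, into the terminal alkyne (adds C17).

**Step 10**
Reactants: 12 alkynyl ketone
Product: 13 TMSE [5-hydroxy-6-methylidene-2-(PMB-oxymethyl)bicyclo[3.2.1]oct-1-yl]acetate (CH2OPMB syn to the one-carbon bridge C14; anti to the C15–C16 bridge)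
Conditions: SmI2, HMPA, t-BuOH, THF, 0 °C
Reagents that add atoms: none
Why: Ketyl–alkyne 5-exo-dig radical cyclisation forms ring D with the 13-hydroxy-16-methylene unit; the configuration at C13 is dictated by C8 because the propargyl arm can only bridge from its own face.

**Step 11**
Reactants: 13 tertiary alcohol
Product: 14 13-O-triethylsilyl ether of 13
Conditions: Et3SiOSO2CF3, 2,6-lutidine, CH2Cl2, −78 to 0 °C
Reagents that add atoms: triethylsilyl trifluoromethanesulfonate, CC[Si](CC)(CC)OS(=O)(=O)C(F)(F)F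
Why: Silylation of the bridgehead alcohol with the silyl triflate protects it for the organometallic steps.

**Step 12**
Reactants: 14 ester
Product: 17 TMSE 2-[2-(PMB-oxymethyl)-6-methylidene-5-(triethylsilyloxy)bicyclo[3.2.1]oct-1-yl]prop-2-enoate, via dimethylaminomethyl ester 15 (not isolated), via trimethylammonium iodide 16 (not isolated)
Conditions: LiN(iPr)2, THF, −78 °C; CH2=NMe2+ I−; then MeI, CH2Cl2; then DBU, rt
Reagents that add atoms: Eschenmoser's salt, C=[N+](C)C.[I-]
Why: Eschenmoser α-methylenation (Mannich reaction, quaternisation, elimination) turns the acetate arm into the 1,1-disubstituted acrylate needed for ring closure.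

**Step 13**
Reactants: 17 PMB ether
Product: 18 primary alcohol (C10–OH) of 17
Conditions: DDQ, CH2Cl2/pH 7 buffer, 0 °C
Reagents that add atoms: none
Why: Oxidative PMB cleavage under neutral conditions leaves the TES ether, the TMSE ester and the alkenes intact.

**Step 14**
Reactants: 18 alcohol
Product: 19 aldehyde (C10 formyl) of 17
Conditions: Dess–Martin periodinane, CH2Cl2, 0 °C
Reagents that add atoms: none
Why: Dess–Martin oxidation gives the aldehyde without base.

**Step 15**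
Reactants: 19 aldehyde
Product: 20 allylic alcohol bearing 1-hydroxyprop-2-enyl at C9 (C10 epimers)
Conditions: CH2=CHMgBr, THF, −78 °C; AcOH, −78 °C
Reagents that add atoms: vinylmagnesium bromide, C=C[Mg]Br
Why: Grignard 1,2-addition to the aldehyde (much faster than attack on the hindered acrylate) supplies C5; the new carbinol centre is oxidised away in step 17.

**Step 16**
Reactants: 20 diene
Product: 21 tricyclic cyclopentenol of rings B/C/D (10-hydroxy-Δ5-ene 7-TMSE ester; C10 epimers)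
Conditions: second-generation Grubbs catalyst RuCl2(=CHPh)(PCy3)(H2IMes) (5 mol %), CH2Cl2, 40 °C
Reagents that add atoms: none
Why: Ring-closing metathesis of the vinyl carbinol with the acrylate closes the cis-fused ring B; the hindered 16-methylene does not compete.

**Step 17**
Reactants: 21 cyclopentenol
Product: 22 tricyclic enone ester (C10 ketone; Δ5; B/C cis-fused)
Conditions: Dess–Martin periodinane, CH2Cl2, rt
Reagents that add atoms: none
Why: Dess–Martin oxidation gives the 4-oxocyclopentene ester, in which C9, now α to the ketone, sits in its thermodynamically preferred cis-fused arrangement.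

**Step 18**
Reactants: 22 enone ester
Product: 24 10β-vinyl 10α-propanoate of the tricycle, via bromomagnesium alkoxide 23 (not isolated)
Conditions: CH2=CHMgBr, LaCl3·2LiCl (0.3 equiv), THF, −78 °C; then (EtCO)2O, −78 to 0 °C
Reagents that add atoms: vinylmagnesium bromide, C=C[Mg]Br; propionic anhydride, CCC(=O)OC(=O)CC
Why: LaCl3·2LiCl-assisted 1,2-addition of the Grignard reagent occurs from the convex β-face, anti to cis-fused ring C, which sets C10 (O α, vinyl β); the alkoxide is acylated in situ.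

**Step 19**
Reactants: 24 propanoate
Product: 25 19,10-lactone bearing H at C4 (C4 epimers; 5β-H; 6β-CO2TMSE; 10β-vinyl)
Conditions: KN(SiMe3)2, THF, −78 to −40 °C; AcOH
Reagents that add atoms: none
Why: Intramolecular Michael addition (5-exo-trig) of the propanoate enolate, delivered on the α-face by the C10–O tether, sets H-5 β in the cis-fused γ-lactone; C6 takes the more stable 6β-ester configuration, trans to the new C4–C5 bond, and is re-equilibrated if needed.

**Step 20**
Reactants: 25 lactone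
Product: 26 4-(1-hydroxyprop-2-enyl) lactone aldol adduct (C3 epimers)
Conditions: LiN(iPr)2 (1.1 equiv), THF, −78 °C; CH2=CHCHO; AcOH, −78 °C
Reagents that add atoms: acrolein, C=CC=O
Why: Aldol addition of the lactone enolate (its α-proton is more acidic and less hindered than H-6) to acrolein from the convex face, anti to C6, fixes quaternary C4 with the C3 branch cis to the C10 vinyl group.

**Step 21**
Reactants: 26 diene
Product: 27 13-O-TES gibberellic acid TMSE ester and its 3-epimer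
Conditions: second-generation Grubbs catalyst RuCl2(=CHPh)(PCy3)(H2IMes) (5 mol %), CH2Cl2, 40 °C
Reagents that add atoms: none
Why: Ring-closing metathesis of the two monosubstituted alkenes forms ring A with the Δ1 alkene.

**Step 22**
Reactants: 27 allylic alcohol
Product: 28 13-O-TES 3-dehydrogibberellic acid TMSE ester (3-oxo-1-ene)
Conditions: Dess–Martin periodinane, CH2Cl2, rt
Reagents that add atoms: none
Why: Oxidation converges both C3 epimers to the enone, so the aldol selectivity at C3 is irrelevant.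

**Step 23**
Reactants: 28 enone
Product: 29 1β,2β-epoxy-3-ketone
Conditions: t-BuOOH, DBU, CH2Cl2, 0 °C
Reagents that add atoms: tert-butyl hydroperoxide, CC(C)(C)OO
Why: Weitz–Scheffer nucleophilic epoxidation under non-aqueous conditions attacks C1 from the β-face, anti to the α-lactone bridge, and spares the β-keto lactone.

**Step 24**
Reactants: 29 epoxy ketone
Product: 30 13-O-TES 3-dehydro-GA55 TMSE ester (1β-hydroxy-3-ketone)
Conditions: SmI2 (2.2 equiv), THF/MeOH, −90 °C
Reagents that add atoms: none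
Why: Reductive cleavage of the Cα–O bond of the α,β-epoxy ketone keeps the C1–O bond, so the 1β-hydroxyl is formed with retention.

**Step 25**
Reactants: 30 protected keto ester
Product: 31 3-dehydro-GA55 (1β,13-dihydroxy-3-oxo 19,10-lactone 7-acid)
Conditions: Bu4NF, AcOH (buffer), THF, 0 °C to rt
Reagents that add atoms: none
Why: Fluoride cleaves the TMSE ester by β-elimination and the TES ether in one operation; the acetic acid buffer protects the β-hydroxy ketone.

**Step 26**
Reactants: 31 keto acid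
Product: 32 GA55
Conditions: ketoreductase (NADPH-dependent carbonyl reductase selected from a screening panel), NADP+ (cat.), i-PrOH, phosphate buffer pH 7, DMSO (5 %), 30 °C
Reagents that add atoms: none
Why: Enzymatic carbonyl reduction by a ketoreductase delivers hydride to one face of the C3 ketone to give the axial 3β-alcohol, cis to the 1β-hydroxyl, at neutral pH where the β-hydroxy lactone cannot epimerise by retro-aldol reaction.

## Compound list

1 | 3-acryloyl-1,3-oxazolidin-2-one | C=CC(=O)N1CCOC1=O | starting material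
2 | (E)-buta-1,3-dien-1-yl acetate | CC(=O)O/C=C/C=C | starting material
3 | 3-{[(1R,2S)-2-acetoxycyclohex-3-en-1-yl]carbonyl}-1,3-oxazolidin-2-one | CC(=O)O[C@H]1C=CCC[C@H]1C(=O)N1CCOC1=O | intermediate
4 | (1S,6S)-6-(hydroxymethyl)cyclohex-2-en-1-ol | O[C@H]1C=CCC[C@H]1CO | intermediate
5 | dibutylstannylene acetal of 4 | CCCC[Sn]2(CCCC)O[C@H]1C=CCC[C@H]1CO2 | intermediate
6 | (1S,6S)-6-[(4-methoxybenzyloxy)methyl]cyclohex-2-en-1-ol | O[C@H]1C=CCC[C@H]1COCc1ccc(OC)cc1 | intermediate
7 | (6S)-6-[(4-methoxybenzyloxy)methyl]cyclohex-2-en-1-one | O=C1C=CCC[C@H]1COCc1ccc(OC)cc1 | intermediate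
8 | TMSE 2-[(6S)-1-hydroxy-6-(PMB-oxymethyl)cyclohex-2-en-1-yl]acetate (C1 epimers) | OC1(CC(=O)OCC[Si](C)(C)C)C=CCC[C@H]1COCc1ccc(OC)cc1 | intermediate
9 | TMSE 2-[(6R)-6-(PMB-oxymethyl)-3-oxocyclohex-1-en-1-yl]acetate | O=C1C=C(CC(=O)OCC[Si](C)(C)C)[C@H](COCc2ccc(OC)cc2)CC1 | intermediate
10 | TMSE 2-[(1R,2R)-1-allyl-2-(PMB-oxymethyl)-5-oxocyclohexyl]acetate | C=CC[C@]1(CC(=O)OCC[Si](C)(C)C)CC(=O)CC[C@H]1COCc1ccc(OC)cc1 | intermediate
11 | TMSE 2-[(1R,2R)-2-(PMB-oxymethyl)-5-oxo-1-(2-oxoethyl)cyclohexyl]acetate | O=CC[C@]1(CC(=O)OCC[Si](C)(C)C)CC(=O)CC[C@H]1COCc1ccc(OC)cc1 | intermediate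
12 | TMSE 2-[(1R,2R)-2-(PMB-oxymethyl)-5-oxo-1-(prop-2-ynyl)cyclohexyl]acetate | C#CC[C@]1(CC(=O)OCC[Si](C)(C)C)CC(=O)CC[C@H]1COCc1ccc(OC)cc1 | intermediate
13 | TMSE [5-hydroxy-6-methylidene-2-(PMB-oxymethyl)bicyclo[3.2.1]oct-1-yl]acetate | C=C1C[C@]2(CC(=O)OCC[Si](C)(C)C)C[C@@]1(O)CC[C@H]2COCc1ccc(OC)cc1 | intermediate
14 | 13-O-triethylsilyl ether of 13 | C=C1C[C@]2(CC(=O)OCC[Si](C)(C)C)C[C@@]1(O[Si](CC)(CC)CC)CC[C@H]2COCc1ccc(OC)cc1 | intermediate
15 | α-(dimethylaminomethyl) ester from 14 (C6 epimers) | C=C1C[C@]2(C(CN(C)C)C(=O)OCC[Si](C)(C)C)C[C@@]1(O[Si](CC)(CC)CC)CC[C@H]2COCc1ccc(OC)cc1 | intermediate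
16 | trimethylammonium iodide of 15 | C=C1C[C@]2(C(C[N+](C)(C)C)C(=O)OCC[Si](C)(C)C)C[C@@]1(O[Si](CC)(CC)CC)CC[C@H]2COCc1ccc(OC)cc1.[I-] | intermediate
17 | TMSE 2-[2-(PMB-oxymethyl)-6-methylidene-5-(triethylsilyloxy)bicyclo[3.2.1]oct-1-yl]prop-2-enoate | C=C1C[C@]2(C(=C)C(=O)OCC[Si](C)(C)C)C[C@@]1(O[Si](CC)(CC)CC)CC[C@H]2COCc1ccc(OC)cc1 | intermediate
18 | primary alcohol (C10–OH) of 17 | C=C1C[C@]2(C(=C)C(=O)OCC[Si](C)(C)C)C[C@@]1(O[Si](CC)(CC)CC)CC[C@H]2CO | intermediate
19 | aldehyde (C10 formyl) of 17 | C=C1C[C@]2(C(=C)C(=O)OCC[Si](C)(C)C)C[C@@]1(O[Si](CC)(CC)CC)CC[C@H]2C=O | intermediate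
20 | allylic alcohol bearing 1-hydroxyprop-2-enyl at C9 (C10 epimers) | C=C1C[C@]2(C(=C)C(=O)OCC[Si](C)(C)C)C[C@@]1(O[Si](CC)(CC)CC)CC[C@H]2C(O)C=C | intermediate
21 | tricyclic cyclopentenol of rings B/C/D (10-hydroxy-Δ5-ene 7-TMSE ester; C10 epimers) | C=C1C[C@]23C[C@@]1(O[Si](CC)(CC)CC)CC[C@H]2C(O)C=C3C(=O)OCC[Si](C)(C)C | intermediate
22 | tricyclic enone ester (C10 ketone; Δ5; B/C cis-fused) | C=C1C[C@]23C[C@@]1(O[Si](CC)(CC)CC)CC[C@H]2C(=O)C=C3C(=O)OCC[Si](C)(C)C | intermediate
23 | bromomagnesium alkoxide of the 10β-vinyl carbinol | C=C1C[C@]23C[C@@]1(O[Si](CC)(CC)CC)CC[C@H]2[C@@](C=C)(O[Mg]Br)C=C3C(=O)OCC[Si](C)(C)C | intermediate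
24 | 10β-vinyl 10α-propanoate of the tricycle | C=C1C[C@]23C[C@@]1(O[Si](CC)(CC)CC)CC[C@H]2[C@@](C=C)(OC(=O)CC)C=C3C(=O)OCC[Si](C)(C)C | intermediate
25 | 19,10-lactone bearing H at C4 (C4 epimers; 5β-H; 6β-CO2TMSE; 10β-vinyl) | C=C1C[C@]23C[C@@]1(O[Si](CC)(CC)CC)CC[C@H]2[C@@]1(C=C)OC(=O)C(C)[C@H]1[C@@H]3C(=O)OCC[Si](C)(C)C | intermediate
26 | 4-(1-hydroxyprop-2-enyl) lactone aldol adduct (C3 epimers) | C=C1C[C@]23C[C@@]1(O[Si](CC)(CC)CC)CC[C@H]2[C@@]1(C=C)OC(=O)[C@@](C)([C@H]1[C@@H]3C(=O)OCC[Si](C)(C)C)C(O)C=C | intermediate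
27 | 13-O-TES gibberellic acid TMSE ester and its 3-epimer | C=C1C[C@]23C[C@@]1(O[Si](CC)(CC)CC)CC[C@H]2[C@@]12OC(=O)[C@@](C)([C@H]1[C@@H]3C(=O)OCC[Si](C)(C)C)C(O)C=C2 | intermediate
28 | 13-O-TES 3-dehydrogibberellic acid TMSE ester (3-oxo-1-ene) | C=C1C[C@]23C[C@@]1(O[Si](CC)(CC)CC)CC[C@H]2[C@@]12OC(=O)[C@@](C)([C@H]1[C@@H]3C(=O)OCC[Si](C)(C)C)C(=O)C=C2 | intermediate
29 | 1β,2β-epoxy-3-ketone | C=C1C[C@]23C[C@@]1(O[Si](CC)(CC)CC)CC[C@H]2[C@@]12OC(=O)[C@@](C)([C@H]1[C@@H]3C(=O)OCC[Si](C)(C)C)C(=O)[C@H]4O[C@H]42 | intermediate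
30 | 13-O-TES 3-dehydro-GA55 TMSE ester | C=C1C[C@]23C[C@@]1(O[Si](CC)(CC)CC)CC[C@H]2[C@@]12OC(=O)[C@@](C)([C@H]1[C@@H]3C(=O)OCC[Si](C)(C)C)C(=O)C[C@H]2O | intermediate
31 | 3-dehydro-GA55 | C=C1C[C@]23C[C@@]1(O)CC[C@H]2[C@@]12OC(=O)[C@@](C)([C@H]1[C@@H]3C(=O)O)C(=O)C[C@H]2O | intermediate
32 | GA55 | C=C1C[C@]23C[C@@]1(O)CC[C@H]2[C@@]12OC(=O)[C@@](C)([C@H]1[C@@H]3C(=O)O)[C@@H](O)C[C@H]2O | target

## Summary

Total step count: 26. Longest linear sequence: 26 steps (fully linear from 1 and 2).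

**Steps most likely to fail**

Step 7 (Sakurai formation of quaternary C8 next to C9, with a Lewis-acid-sensitive PMB ether). The fallback sets out from 9 and comes back at 11. CuBr·SMe2-mediated conjugate addition of vinylmagnesium bromide (CH2=CHMgBr, CuBr·SMe2, Me3SiCl, THF, −78 °C), again anti to the C9 substituent, gives the C8-vinyl ketone F1. Anti-Markovnikov hydroboration of the vinyl group with 9-BBN and oxidation with NaBO3 gives the 2-hydroxyethyl ketone F2. Dess–Martin oxidation of F2 gives aldehyde 11.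

Step 19 (the propanoate enolate of an allylic ester may undergo ester-enolate Claisen rearrangement or give the wrong C6 epimer).

Step 26 (no ketoreductase in the panel may accept the substrate or give the 3β-alcohol). The fallback sets out from 30 and comes back at 32. Narasaka–Prasad reduction (Et2BOMe, NaBH4, THF/MeOH, −78 °C), directed by the 1β-hydroxyl, gives the syn-1,3-diol, the protected 1β,3β-diol F3. The Bu4NF/AcOH conditions of step 25 then give 32.

## Further compounds

F1 | step 7 | TMSE 2-[(1R,2R)-2-(PMB-oxymethyl)-5-oxo-1-vinylcyclohexyl]acetate | C=C[C@]1(CC(=O)OCC[Si](C)(C)C)CC(=O)CC[C@H]1COCc1ccc(OC)cc1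
F2 | step 7 | TMSE 2-[(1R,2R)-1-(2-hydroxyethyl)-2-(PMB-oxymethyl)-5-oxocyclohexyl]acetate | OCC[C@]1(CC(=O)OCC[Si](C)(C)C)CC(=O)CC[C@H]1COCc1ccc(OC)cc1
F3 | step 26 | 13-O-TES GA55 TMSE ester | C=C1C[C@]23C[C@@]1(O[Si](CC)(CC)CC)CC[C@H]2[C@@]12OC(=O)[C@@](C)([C@H]1[C@@H]3C(=O)OCC[Si](C)(C)C)[C@@H](O)C[C@H]2O
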